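**Plan**

- Retrosynthesis: ring C of the flavanone is cut at O1–C8a and at C2–C3. This gives a chromane-6-carbaldehyde (fragment B, carrying C2 and O1) and an o-bromoaryl methyl ketone (ring A with C3, C4, C4a and C8a). In fragment B the prenyl–C8 bond and the benzylic C4–O bond of a chromene epoxide are cut; in ring A the acetyl–aryl bond.
- Enabling feature: the C4 carbonyl of ring C sits between the C3 methylene and the ring-A carbon C8a. One ketone therefore makes C3 nucleophilic (as its enol silane) and holds a C8a–Br bond next to the oxygen that the aldehyde brings. O1=C2 plus C3–C4–C4a–C8a amounts to a formal oxa-[4+2] annulation.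
- Forward order: the dihydropyran ring of fragment B is present from the start (a commercial chromene) and is oxidised at C3; bromine, the prenyl group and the aldehyde follow. The ring-A ketone is made and silylated separately. Ring C is formed last from the two fragments, and desilylation ends the route.
- Stereochemistry: C3 of the chromane is set by a catalyst-controlled Jacobsen–Katsuki epoxidation and kept through benzylic hydrogenolysis. C2 of the flavanone is set by a chiral boron Lewis acid in the aldol half of the key step and retained in the C–O ring closure.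

Key step: step 10

Assumption: the antipode of the N-tosyltryptophan-derived oxazaborolidinone that leaves the Si face of an aromatic aldehyde open is taken to be the one from (R)-tryptophan; if a test run shows the opposite sense, the (S)-tryptophan-derived antipode takes its place.

**Route**

Step 1
Reactants: 1 2,2-dimethyl-2H-chromene-6-carbonitrile
Product: 2 (3S,4S)-3,4-epoxy-2,2-dimethylchromane-6-carbonitrile
Conditions: chloro[(S,S)-N,N'-bis(3,5-di-tert-butylsalicylidene)cyclohexane-1,2-diaminato]manganese (3 mol%), aq. NaOCl (pH 11.3), 4-phenylpyridine N-oxide, CH2Cl2, 0 °C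
Reagents that add atoms: sodium hypochlorite, [Na+].[O-]Cl
Why: Jacobsen–Katsuki epoxidation, for which 2,2-dimethylchromenes (the 6-cyano compound in particular) are the best substrate class: the oxo-manganese salen species meets the cis C3=C4 bond side-on from the face left open by the (S,S)-diamine, which should set C3 and C4 both as S by catalyst control.

Step 2
Reactants: 2 (3S,4S)-3,4-epoxy-2,2-dimethylchromane-6-carbonitrile
Product: 3 (3S)-3-hydroxy-2,2-dimethylchromane-6-carbonitrile
Conditions: H2 (1 atm), 10% Pd/C, EtOAc, rt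
Reagents that add atoms: none
Why: Catalytic hydrogenolysis of a benzylic epoxide: only the C4–O bond is benzylic and is cleaved on palladium while the C3–O bond stays intact, so the alcohol should keep the S configuration, and the aryl nitrile is slow to reduce at 1 atm if the uptake is stopped at one equivalent of hydrogen.

Step 3
Reactants: 3 (3S)-3-hydroxy-2,2-dimethylchromane-6-carbonitrile
Product: 4 (3S)-8-bromo-3-hydroxy-2,2-dimethylchromane-6-carbonitrile
Conditions: Br2 (1.05 equiv), NaOAc, AcOH, rt
Reagents that add atoms: bromine, BrBr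
Why: Electrophilic aromatic bromination: C8 is the only free position activated by the ring oxygen (ortho to it; the para position carries the nitrile and C5 and C7 are ortho to the nitrile), so monobromination there is expected, with acetate taking up the HBr.

Step 4
Reactants: 4 (3S)-8-bromo-3-hydroxy-2,2-dimethylchromane-6-carbonitrile
Product: 5 (3S)-8-bromo-2,2-dimethyl-3-(triethylsilyloxy)chromane-6-carbonitrile
Conditions: Et3SiCl, imidazole, DMF, rt
Reagents that add atoms: chlorotriethylsilane, CC[Si](Cl)(CC)CC
Why: Silyl ether formation: the hindered secondary alcohol is masked as a triethylsilyl ether, which should survive the coupling, the hydride reduction and the Lewis acid of the later steps and leaves with the other silyl groups in the last step, the stereocentre not being touched.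

Step 5
Reactants: 5 (3S)-8-bromo-2,2-dimethyl-3-(triethylsilyloxy)chromane-6-carbonitrile
Product: 6 (3S)-2,2-dimethyl-8-(3-methylbut-2-en-1-yl)-3-(triethylsilyloxy)chromane-6-carbonitrile
Conditions: tributyl(3-methylbut-2-en-1-yl)stannane, Pd(PPh3)4 (5 mol%), DMF, 90 °C
Reagents that add atoms: tributyl(3-methylbut-2-en-1-yl)stannane, CCCC[Sn](CCCC)(CCCC)CC=C(C)C
Why: Stille coupling: oxidative addition of zerovalent palladium to the C8–Br bond, transmetalation from tin and reductive elimination should deliver the prenyl group through its CH2 terminus (linear product), as is usual for prenylstannanes under triphenylphosphine–palladium catalysis in DMF, and the nitrile and the silyl ether are inert.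

Step 6
Reactants: 6 (3S)-2,2-dimethyl-8-(3-methylbut-2-en-1-yl)-3-(triethylsilyloxy)chromane-6-carbonitrile
Product: 7 (3S)-2,2-dimethyl-8-(3-methylbut-2-en-1-yl)-3-(triethylsilyloxy)chromane-6-carbaldehyde
Conditions: i-Bu2AlH (1.2 equiv), toluene, −78 °C; then aq. potassium sodium tartrate
Reagents that add atoms: water, O
Why: Partial reduction of a nitrile: one hydride from i-Bu2AlH gives the N-aluminio imine, which is stable at −78 °C and is hydrolysed on work-up to the aldehyde, while the silyl ether and the trisubstituted alkene do not react.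

Step 7
Reactants: 8 5-bromobenzene-1,3-diol
Product: 9 1-(2-bromo-4,6-dihydroxyphenyl)ethanone
Conditions: MeCN, ZnCl2, HCl (g), Et2O, 0 °C; then H2O, reflux
Reagents that add atoms: acetonitrile, CC#N; water, O
Why: Houben–Hoesch acylation: the nitrilium electrophile should attack the resorcinol para to one hydroxyl and ortho to the other, next to bromine, as it does with resorcinol and orcinol, and hydrolysis of the ketiminium chloride gives the ketone; the isomer acylated between the two hydroxyls is the expected minor product and is removed by crystallisation.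

Step 8
Reactants: 9 1-(2-bromo-4,6-dihydroxyphenyl)ethanone
Product: 10 1-[2-bromo-4,6-bis(triisopropylsilyloxy)phenyl]ethanone
Conditions: i-Pr3SiOTf (2.3 equiv), 2,6-lutidine, CH2Cl2, 0 °C to rt
Reagents that add atoms: triisopropylsilyl trifluoromethanesulfonate, CC(C)[Si](OS(=O)(=O)C(F)(F)F)(C(C)C)C(C)C
Why: Silylation of phenols: the silyl triflate with the weak, hindered base 2,6-lutidine should silylate both hydroxyls, the chelated ortho one included, without enolising the ketone, and the bulky aryl silyl ethers stand up to the phosphate base of step 10.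

Step 9
Reactants: 10 1-[2-bromo-4,6-bis(triisopropylsilyloxy)phenyl]ethanone
Product: 11 {1-[2-bromo-4,6-bis(triisopropylsilyloxy)phenyl]ethenyloxy}trimethylsilane
Conditions: Me3SiOTf, Et3N, CH2Cl2, 0 °C
Reagents that add atoms: trimethylsilyl trifluoromethanesulfonate, C[Si](C)(C)OS(=O)(=O)C(F)(F)F
Why: Soft enolisation: O-silylation of the carbonyl by the triflate and loss of a methyl proton to triethylamine give the only possible (terminal) trimethylsilyl enol ether, the C3 nucleophile of the key step.

Step 10
Reactants: 11 {1-[2-bromo-4,6-bis(triisopropylsilyloxy)phenyl]ethenyloxy}trimethylsilane; 7 (3S)-2,2-dimethyl-8-(3-methylbut-2-en-1-yl)-3-(triethylsilyloxy)chromane-6-carbaldehyde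
Product: 14 (2S)-2-[(3S)-2,2-dimethyl-8-(3-methylbut-2-en-1-yl)-3-(triethylsilyloxy)chroman-6-yl]-5,7-bis(triisopropylsilyloxy)chroman-4-one, via (S)-aldol trimethylsilyl ether 12 (not isolated), via free (S)-aldol 13 (not isolated)
Conditions: (a) (4R)-2-butyl-4-(1H-indol-3-ylmethyl)-3-(4-methylphenylsulfonyl)-1,3,2-oxazaborolidin-5-one (20 mol%), EtCN, −78 to −40 °C; (b) MeOH, 0 °C, then solvent exchange to toluene; (c) Pd(OAc)2 (5 mol%), 2-(di-tert-butylphosphino)-1,1'-binaphthyl (6 mol%), K3PO4, toluene, 65 °C, same flask
Reagents that add atoms: none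
Why: Formal oxa-[4+2] annulation between the aldehyde O1=C2 and the C3–C4–C4a–C8a unit of the ketone, run in one flask: the chiral boron Lewis acid binds the aldehyde and the terminal carbon of enol silane 11 (C3) adds to its Si face through an open transition state with silyl transfer to O1, a Mukaiyama aldol addition of the kind established for aryl methyl ketone enol silanes and aromatic aldehydes under N-sulfonyl amino acid oxazaborolidinones. Methanol then frees the carbinol, zerovalent palladium inserts into the C8a–Br bond, the hydroxyl is deprotonated only once it is bound to palladium, and C–O reductive elimination forms O1–C8a, as in the Buchwald–Hartwig-type cyclisation of secondary alcohols onto aryl bromides. Ring C is the only ring closed, by reductive elimination from a seven-membered aryl(alkoxo)palladium chelate that contracts to the six-membered pyranone. C2 is the only new stereocentre: it is set by the catalyst in the aldol addition (the distant chromanol centre has no say) and keeps its configuration in the ring closure because the C2–O1 bond is never broken, so (3S)-13 should give (2S)-14. The step needs Si-face addition, ring closure faster than β-hydride elimination from the palladium alkoxide, and the absence of free alkoxide or enolate, which would cleave the aldol by retro-aldol reaction or dehydrate it to the chalcone. The bulky di-tert-butylphosphine, the insoluble weak base and the substrate itself secure these, since the single C4 carbonyl both makes C3 nucleophilic and holds the ortho C8a–Br bond within reach of O1, while both phenols are silylated and cannot take part.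

Step 11
Reactants: 14 (2S)-2-[(3S)-2,2-dimethyl-8-(3-methylbut-2-en-1-yl)-3-(triethylsilyloxy)chroman-6-yl]-5,7-bis(triisopropylsilyloxy)chroman-4-one
Product: 15 (2S)-5,7-dihydroxy-2-[(3S)-3-hydroxy-2,2-dimethyl-8-(3-methylbut-2-en-1-yl)chroman-6-yl]chroman-4-one
Conditions: Bu4NF (1 M in THF), AcOH (1 equiv per fluoride), THF, 0 °C to rt
Reagents that add atoms: none
Why: Fluoride-mediated desilylation: fluoride cleaves the two aryl triisopropylsilyl ethers and the triethylsilyl ether, and the acetic acid buffer keeps the phenols protonated so that ring C should not open to the chalcone, which would scramble C2.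

**Compound list**

1 | 2,2-dimethyl-2H-chromene-6-carbonitrile | CC1(C)C=Cc2cc(C#N)ccc2O1 | starting material
2 | (3S,4S)-3,4-epoxy-2,2-dimethylchromane-6-carbonitrile | N#Cc1ccc2OC(C)(C)[C@H]3O[C@H]3c2c1 | intermediate
3 | (3S)-3-hydroxy-2,2-dimethylchromane-6-carbonitrile | N#Cc1ccc2OC(C)(C)[C@@H](O)Cc2c1 | intermediate
4 | (3S)-8-bromo-3-hydroxy-2,2-dimethylchromane-6-carbonitrile | N#Cc1cc(Br)c2OC(C)(C)[C@@H](O)Cc2c1 | intermediate
5 | (3S)-8-bromo-2,2-dimethyl-3-(triethylsilyloxy)chromane-6-carbonitrile | N#Cc1cc(Br)c2OC(C)(C)[C@@H](O[Si](CC)(CC)CC)Cc2c1 | intermediate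
6 | (3S)-2,2-dimethyl-8-(3-methylbut-2-en-1-yl)-3-(triethylsilyloxy)chromane-6-carbonitrile | N#Cc1cc(CC=C(C)C)c2OC(C)(C)[C@@H](O[Si](CC)(CC)CC)Cc2c1 | intermediate
7 | (3S)-2,2-dimethyl-8-(3-methylbut-2-en-1-yl)-3-(triethylsilyloxy)chromane-6-carbaldehyde | O=Cc1cc(CC=C(C)C)c2OC(C)(C)[C@@H](O[Si](CC)(CC)CC)Cc2c1 | intermediate
8 | 5-bromobenzene-1,3-diol | Oc1cc(O)cc(Br)c1 | starting material
9 | 1-(2-bromo-4,6-dihydroxyphenyl)ethanone | CC(=O)c1c(O)cc(O)cc1Br | intermediate
10 | 1-[2-bromo-4,6-bis(triisopropylsilyloxy)phenyl]ethanone | CC(=O)c1c(O[Si](C(C)C)(C(C)C)C(C)C)cc(O[Si](C(C)C)(C(C)C)C(C)C)cc1Br | intermediate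
11 | {1-[2-bromo-4,6-bis(triisopropylsilyloxy)phenyl]ethenyloxy}trimethylsilane | C=C(O[Si](C)(C)C)c1c(O[Si](C(C)C)(C(C)C)C(C)C)cc(O[Si](C(C)C)(C(C)C)C(C)C)cc1Br | intermediate
12 | (3S)-1-[2-bromo-4,6-bis(triisopropylsilyloxy)phenyl]-3-[(3S)-2,2-dimethyl-8-(3-methylbut-2-en-1-yl)-3-(triethylsilyloxy)chroman-6-yl]-3-(trimethylsilyloxy)propan-1-one | O=C(C[C@H](O[Si](C)(C)C)c1cc(CC=C(C)C)c2OC(C)(C)[C@@H](O[Si](CC)(CC)CC)Cc2c1)c1c(O[Si](C(C)C)(C(C)C)C(C)C)cc(O[Si](C(C)C)(C(C)C)C(C)C)cc1Br | intermediate
13 | (3S)-1-[2-bromo-4,6-bis(triisopropylsilyloxy)phenyl]-3-[(3S)-2,2-dimethyl-8-(3-methylbut-2-en-1-yl)-3-(triethylsilyloxy)chroman-6-yl]-3-hydroxypropan-1-one | O=C(C[C@H](O)c1cc(CC=C(C)C)c2OC(C)(C)[C@@H](O[Si](CC)(CC)CC)Cc2c1)c1c(O[Si](C(C)C)(C(C)C)C(C)C)cc(O[Si](C(C)C)(C(C)C)C(C)C)cc1Br | intermediate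
14 | (2S)-2-[(3S)-2,2-dimethyl-8-(3-methylbut-2-en-1-yl)-3-(triethylsilyloxy)chroman-6-yl]-5,7-bis(triisopropylsilyloxy)chroman-4-one | CC(C)=CCc1cc([C@@H]2CC(=O)c3c(O[Si](C(C)C)(C(C)C)C(C)C)cc(O[Si](C(C)C)(C(C)C)C(C)C)cc3O2)cc2c1OC(C)(C)[C@@H](O[Si](CC)(CC)CC)C2 | intermediate
15 | (2S)-5,7-dihydroxy-2-[(3S)-3-hydroxy-2,2-dimethyl-8-(3-methylbut-2-en-1-yl)chroman-6-yl]chroman-4-one | CC(C)=CCc1cc([C@@H]2CC(=O)c3c(O)cc(O)cc3O2)cc2c1OC(C)(C)[C@@H](O)C2 | target

**Count and risks**

Total step count: 11. Longest linear sequence: 8 steps (steps 1–6, 10 and 11, from 1 to 15).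

Steps most likely to fail:

Step 10. The β-hydroxy ketone may suffer retro-aldol cleavage or dehydration under the base of the palladium stage, the palladium alkoxide may undergo β-hydride elimination instead of ring closure, or the facial selectivity of the aldol addition may be poor with the di-ortho-substituted enol silane. The fallback closes ring C from the other side, at C2 with inversion; it sets out from 7 and comes back at 14. Commercial 2',4',6'-trihydroxyacetophenone is silylated at the 4'- and one 2'-hydroxyl (i-Pr3SiCl, imidazole, DMF) to give 1-[2-hydroxy-4,6-bis(triisopropylsilyloxy)phenyl]ethanone F1. Me3SiOTf and Et3N turn it into trimethyl({1-[2-(trimethylsilyloxy)-4,6-bis(triisopropylsilyloxy)phenyl]ethenyl}oxy)silane F2. Mukaiyama aldol addition of F2 to 7 under the antipodal, (S)-tryptophan-derived oxazaborolidinone, followed by citric acid in MeOH at 0 °C, should give (3R)-3-[(3S)-2,2-dimethyl-8-(3-methylbut-2-en-1-yl)-3-(triethylsilyloxy)chroman-6-yl]-3-hydroxy-1-[2-hydroxy-4,6-bis(triisopropylsilyloxy)phenyl]propan-1-one F3. An intramolecular Mitsunobu etherification (PPh3, DIAD, THF, 0 °C) then joins the phenol oxygen to C2 with inversion and gives 14.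

Step 5. The prenyl group may be transferred through its tertiary carbon (reverse prenylation), or transmetalation next to the ring oxygen may be slow. The fallback builds the prenyl group by olefin metathesis; it sets out from 5 and comes back at 6. Stille coupling of 5 with allyltributylstannane (Pd(PPh3)4, DMF, 90 °C) gives (3S)-2,2-dimethyl-8-(prop-2-en-1-yl)-3-(triethylsilyloxy)chromane-6-carbonitrile F4. Cross metathesis with 2-methylbut-2-ene (second-generation Grubbs catalyst, CH2Cl2, 40 °C) converts the allyl into the prenyl group and gives 6.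

Step 7. The electrophile may attack between the two hydroxyls, or a second acylation may follow. The fallback acylates the dimethyl ether, where attack para to a methoxy group and next to bromine is the known course; it sets out from 8 and comes back at 9. O-Methylation (MeI, K2CO3, acetone) gives 1-bromo-3,5-dimethoxybenzene F5. Friedel–Crafts acetylation (AcCl, AlCl3, CH2Cl2, 0 °C) gives 1-(2-bromo-4,6-dimethoxyphenyl)ethanone F6. Demethylation with BBr3 (CH2Cl2, −78 °C to rt) gives 9.

Further compounds
F1 | step 10 | 1-[2-hydroxy-4,6-bis(triisopropylsilyloxy)phenyl]ethanone | CC(=O)c1c(O)cc(O[Si](C(C)C)(C(C)C)C(C)C)cc1O[Si](C(C)C)(C(C)C)C(C)C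
F2 | step 10 | trimethyl({1-[2-(trimethylsilyloxy)-4,6-bis(triisopropylsilyloxy)phenyl]ethenyl}oxy)silane | C=C(O[Si](C)(C)C)c1c(O[Si](C)(C)C)cc(O[Si](C(C)C)(C(C)C)C(C)C)cc1O[Si](C(C)C)(C(C)C)C(C)C
F3 | step 10 | (3R)-3-[(3S)-2,2-dimethyl-8-(3-methylbut-2-en-1-yl)-3-(triethylsilyloxy)chroman-6-yl]-3-hydroxy-1-[2-hydroxy-4,6-bis(triisopropylsilyloxy)phenyl]propan-1-one | O=C(C[C@@H](O)c1cc(CC=C(C)C)c2OC(C)(C)[C@@H](O[Si](CC)(CC)CC)Cc2c1)c1c(O)cc(O[Si](C(C)C)(C(C)C)C(C)C)cc1O[Si](C(C)C)(C(C)C)C(C)C
F4 | step 5 | (3S)-2,2-dimethyl-8-(prop-2-en-1-yl)-3-(triethylsilyloxy)chromane-6-carbonitrile | N#Cc1cc(CC=C)c2OC(C)(C)[C@@H](O[Si](CC)(CC)CC)Cc2c1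
F5 | step 7 | 1-bromo-3,5-dimethoxybenzene | COc1cc(OC)cc(Br)c1
F6 | step 7 | 1-(2-bromo-4,6-dimethoxyphenyl)ethanone | CC(=O)c1c(OC)cc(OC)cc1Br
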